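The earlier runs and the new flask are calculated on assumed constants.

Time stops mattering early in flask alpha: its product reads 12.1% at 2.50 h and 12.2% at 10.0 h. So we ask what share of the charge ends as product, and how soon it gets there.

all flasks: substrate 0.012 M

|  | enzyme | remark | time |
|---|---|---|---|
| alpha | 1.2 µM | the very flask that is asked about, followed so far |  |
| zeta | 2.4 µM | run made earlier |  |
| flask | 1.2 µM |  | 10 h |

alpha run (percent of the substrate charged)

| time / h | product / % | substrate / % |
|---|---|---|
| 2.50 | 12.1 | 13.9 |
| 5.00 | 11.4 | 14.1 |
| 8.00 | 11.8 | 13.4 |
| 10.0 | 12.2 | 13.4 |

zeta run (percent of the substrate charged)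

| time / min | product / % | substrate / % |
|---|---|---|
| 6.00 | 4.5 | 15.3 |
| 15.0 | 6.9 | 14.2 |
| 30.0 | 9.0 | 13.2 |
| 50.0 | 10.1 | 13.4 |

(each reading ± 0.5 percentage points)

1. product, in percent of the substrate first charged, at 10 h
2. which option adds most product ("none" when 2 percentage points or less is all one gets) (Friday's / Thursday's / Tuesday's / Monday's / none)
3. product present, with what was taken out counted in, in percent of the substrate first charged, after Thursday's
4. product present, with what was taken out counted in, in percent of the substrate first charged, after Tuesday's

- Friday's: at 10 h add enzyme, 100% of the amount charged, then wait 5.0 h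
- Thursday's: change nothing and wait 5.0 h more
- Tuesday's: at 10 h add substrate, 50.0% of the amount charged, then wait 5.0 h
- Monday's: at 10 h take out 90% of the product then present, then wait 5.0 h

- removed product is counted in
- the earlier runs were read with a standard deviation of 0.5 percentage points
- additions bring no volume worth counting

We build our reckoning one process at a time.

1. Main step: substrate to product, reversible. Alpha's readings average 11.9% product, with a scatter of about 0.25 percentage points on that mean, and 13.7% substrate. The ratio [product]/[substrate] reads 0.867. With this step alone, product would reach 46.4% of the charge.

2. Add a reservoir. The two readings leave 74.4% of alpha's charge unread, 5.43 times [substrate]. With it the number comes down to the measured mean, which we call the plateau share, the part of all material in the flask that stands as product at rest. We read alpha's level as thermodynamic control.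

3. Add the enzyme, which we take to set the pace. Roughly, [product] = plateau × (1 − exp(−t/τ)). Zeta's reading at 30.0 min gives τ = 21.2 min. With pace proportional to enzyme, alpha has 42.3 min. The wait of 5.0 h is longer than that, and by this estimate leaves 0.0832% of a gap open.

4. Each option then gives the plateau share of the material then in the flask. Waiting or adding enzyme leaves that material unchanged, so the product stays at 11.9%. Tuesday's gives 17.8%. Monday's removes 10.7%, and the rest refills to a total of 21.3%, more than Tuesday's, so we choose Monday's.

The forecast gives 11.9% (11.4% to 12.4%), Monday's, 12% (11.4% to 12.6%) and 17.9% (16% to 19%): “Zeta, with twice the enzyme, heads for the same plateau rather than twice it, so this is equilibrium, not enzyme death.” Its figures for Thursday's and Tuesday's stand a little above ours.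

The flask gives 12.0%, 12.0% after Thursday's and 17.9% after Tuesday's, and Monday's adds most. The forecast's figure for now would be wrong for a much earlier look: with alpha's enzyme at zeta's last reading time, 50.0 min, product is 8.16%, below the forecast's low end. The plateau share gives Monday's gain as 9.4 points; the flask gives 9.5 points.

    substrate + enzyme ⇌ complex (K = 110 /M, k = 3.35 × 10⁵ /M/s)
    complex ⇌ enzyme + product (K = 0.00802 M, k = 2.51 /s)
    substrate ⇌ dormant form (K = 5.50, k = 0.0112 /s)

A neighbour flask charged with 0.048 M substrate, all else held, should by the plateau share reach 11.9% of its charge, or 0.00571 M. The computed product there is 11.9%.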